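**Retrosynthetic overview**

1. Target ⇒ (ester/acetate interchange at C17) ⇒ ring B opened at O–C16 and C15–C17, giving a C2-hydroxy allene C1=C15=C16 exocyclic to the 14-membered carbocycle (ring A); forward, this is re-closed by oxypalladation with CO capture.
2. Exocyclic allene ⇒ C1–C14 disconnection: SN2' attack of a C14 alkylborane on a C1≡C15–C16 propargylic carbonate, which closes ring A.
3. Structural feature used: the ring B atoms O, C2, C1, C15, C16 are a but-2-yne-1,4-diol in disguise. Bonding C14 to C1 turns the alkyne into a 1,1-disubstituted allene, and the tetrasubstituted C1=C15 alkene later grows out of that allene instead of out of a hindered coupling.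
4. Open chain ⇒ C1–C2 disconnection: catalyst-controlled alkynylation of a C2 enal (C2–C14, fragment 1) with methyl prop-2-ynyl carbonate (C1, C15, C16, fragment 2).
5. Fragment 1 ⇒ (2E,6E)-farnesol (C2–C13 and the three methyls) plus a one-carbon Wittig unit (C14), with the C7–C8 epoxide from a Shi epoxidation; ring order: epoxide, then ring A, then ring B.

Key step: step 12

Remark: atom numbers are those of the target (C1 ring-fusion alkene carbon, C2 O-bearing methine, C14 ring CH2 on C1, C15 alkene carbon bearing C16 and C17; C2–C13 are C1–C12 of farnesol). The ProPhenol antipode is assumed to be the one that transfers the alkynyl group to the Re face of the enal carbonyl (this gives 2S), to be verified by Mosher ester analysis on the first run.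

**Route**

Step 1
Reactants: 1 (2E,6E)-farnesol
Product: 2 (2E,6E)-farnesyl pivalate
Conditions: PivCl, pyridine, DMAP (cat.), CH2Cl2, 0 °C to rt
Reagents that add atoms: pivaloyl chloride, CC(C)(C)C(=O)Cl
Why: Acylation of the primary allylic alcohol with an acid chloride should be clean, and the pivalate is chosen because it outlasts the later acetate methanolysis and inductively deactivates the C3=C4 alkene.

Step 2
Reactants: 2 (2E,6E)-farnesyl pivalate
Product: 3 (2E,6E,10E)-12-hydroxyfarnesyl pivalate (the C13 allylic alcohol in target numbering)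
Conditions: SeO2 (0.3 equiv), tBuOOH (70% aq.), salicylic acid (cat.), CH2Cl2, rt, stopped at partial conversion
Reagents that add atoms: tert-butyl hydroperoxide, CC(C)(C)OO (terminal oxygen source, relayed by catalytic SeO2, O=[Se]=O)
Why: Catalytic SeO2 allylic oxidation (ene reaction followed by [2,3]-sigmatropic rearrangement) should hydroxylate the E-methyl group of the terminal, most electron-rich trisubstituted alkene, the usual site for farnesyl esters, with the E geometry kept.

Step 3
Reactants: 3 (2E,6E,10E)-12-hydroxyfarnesyl pivalate
Product: 4 (2E,6E,10E)-12-acetoxyfarnesyl pivalate (C13 acetate, C2 pivalate)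
Conditions: Ac2O, pyridine, DMAP (cat.), CH2Cl2, 0 °C
Reagents that add atoms: acetic anhydride, CC(=O)OC(C)=O
Why: DMAP-catalysed acetylation of the primary allylic alcohol places a second electron-withdrawing allylic ester next to C11=C12, one that can later be removed without touching the pivalate.

Step 4
Reactants: 4 (2E,6E,10E)-12-acetoxyfarnesyl pivalate
Product: 5 (7S,8S)-7,8-epoxy diester (C13 acetate, C2 pivalate, E-alkenes at C3=C4 and C11=C12)
Conditions: ent-Shi ketone (1,2:4,5-di-O-isopropylidene-β-L-erythro-2,3-hexodiulo-2,6-pyranose, made from L-sorbose, 0.3 equiv), KHSO5 (as 2KHSO5·KHSO4·K2SO4), K2CO3, Bu4NHSO4 (cat.), MeCN–CH2(OMe)2/aq. Na2B4O7 buffer (pH 10.5), 0 °C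
Reagents that add atoms: potassium peroxymonosulfate, [K+].[O-]S(=O)(=O)OO
Why: Shi asymmetric epoxidation should touch only C7=C8, because C3=C4 and C11=C12 each carry a deactivating allylic ester, and the spiro transition state of the L-series ketone delivers oxygen to the face of this E-trisubstituted alkene that gives the (7S,8S)-epoxide (reagent control of both new stereocentres).

Step 5
Reactants: 5 (7S,8S)-7,8-epoxy diester
Product: 6 (7S,8S)-epoxy C13 allylic alcohol, C2 pivalate
Conditions: K2CO3, MeOH, 0 °C
Reagents that add atoms: none
Why: Base-catalysed transesterification with methanol should remove the unhindered acetate far faster than the pivalate and leave the trisubstituted epoxide alone.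

Step 6
Reactants: 6 (7S,8S)-epoxy C13 allylic alcohol, C2 pivalate
Product: 7 (7S,8S)-epoxy C13 enal, C2 pivalate
Conditions: activated MnO2, CH2Cl2, rt
Reagents that add atoms: none
Why: MnO2 allylic oxidation is neutral and selective for the allylic alcohol, so the epoxide, the pivalate and the E geometry of C11=C12 should survive.

Step 7
Reactants: 7 (7S,8S)-epoxy C13 enal, C2 pivalate; 8 methyltriphenylphosphonium bromide
Product: 9 (7S,8S)-epoxy terminal (E)-diene (C11=C12–C13=C14), C2 pivalate
Conditions: 8, KN(SiMe3)2, THF, 0 °C; then 7, −78 to 0 °C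
Reagents that add atoms: methyltriphenylphosphonium bromide (8), C[P+](c1ccccc1)(c1ccccc1)c1ccccc1.[Br-]
Why: Wittig methylenation of the enal with the non-stabilised ylide should install C14 as the terminal carbon of the 1,3-diene, the hindered pivalate and the epoxide being inert to the ylide.

Step 8
Reactants: 9 (7S,8S)-epoxy terminal diene, C2 pivalate
Product: 10 (7S,8S)-epoxy dienyl C2 allylic alcohol
Conditions: iBu2AlH (2.5 equiv), CH2Cl2, −78 °C; aq. KNaC4H4O6 work-up
Reagents that add atoms: none
Why: Reductive ester cleavage with iBu2AlH at −78 °C should free the C2 alcohol under conditions in which a trisubstituted epoxide and a diene are normally untouched.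

Step 9
Reactants: 10 (7S,8S)-epoxy dienyl C2 allylic alcohol
Product: 11 (7S,8S)-epoxy dienyl C2 enal (fragment 1, C2–C14)
Conditions: activated MnO2, CH2Cl2, rt
Reagents that add atoms: none
Why: MnO2 allylic oxidation should again give the E-enal without acid or base, so the epoxide and the diene are not at risk.

Step 10
Reactants: 11 (7S,8S)-epoxy dienyl C2 enal (fragment 1); 12 methyl prop-2-ynyl carbonate (fragment 2)
Product: 13 (2S,7S,8S)-propargylic alcohol carrying the diene and the primary propargylic methyl carbonate
Conditions: 12 (3 equiv), Me2Zn (3 equiv), ProPhenol (2,6-bis[(2-(hydroxydiphenylmethyl)pyrrolidin-1-yl)methyl]-4-methylphenol, Re-face-selective antipode, 20 mol %), Ph3PO (40 mol %), toluene, 0–4 °C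
Reagents that add atoms: none
Why: Catalytic asymmetric alkynylation of an enal by a zinc acetylide under the dinuclear zinc–ProPhenol catalyst should form C1–C2, with C2 set by catalyst control through Re-face delivery of the alkynyl group (2S), while the weakly basic zinc species leave the carbonate and the epoxide intact.

Step 11
Reactants: 13 (2S,7S,8S)-propargylic alcohol
Product: 14 (2S,7S,8S)-C2 tert-butyldimethylsilyl ether with diene and propargylic carbonate
Conditions: TBSCl, imidazole, DMAP (cat.), DMF, 0 °C to rt
Reagents that add atoms: tert-butyldimethylsilyl chloride, CC(C)(C)[Si](C)(C)Cl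
Why: Silyl ether formation masks the C2 hydroxyl so that it neither consumes 9-BBN nor interferes with the allenylpalladium intermediate, and these mild conditions should spare the epoxide and the carbonate.

Step 12
Reactants: 14 (2S,7S,8S)-C2 silyl ether with diene and propargylic carbonate
Product: 16 (2S,7S,8S)-14-membered ring A with exocyclic allene C1=C15=C16 and C2 silyl ether, via B-alkyl-9-BBN borane 15 (not isolated)
Conditions: 9-BBN dimer (1.1 equiv B–H), THF, 0 °C to rt; then syringe-pump addition over about 12 h to Pd(PPh3)4 (10 mol %), degassed THF, 60 °C, final concentration about 1 mM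
Reagents that add atoms: none
Why: Proposed new method: 9-BBN should add to the terminal vinyl group of the diene (boron on C14), leaving the trisubstituted alkenes and the hindered, electron-poor internal alkyne alone; zerovalent palladium then ionises the primary propargylic carbonate in the SN2' sense with loss of CO2 to a divalent allenylpalladium methoxide bonded at C1, the methoxide quaternises the tethered boron, the alkyl group transmetalates and reductive elimination forms C1–C14. The closest known reactions are the intermolecular palladium-catalysed coupling of propargylic carbonates with B-alkyl-9-BBN reagents to allenes under base-free conditions and the B-alkyl Suzuki–Miyaura macrocyclisation; their union as an allene-forming macrocyclisation is the new element. Ring A is closed in exo mode at C1 through a 15-membered palladacycle, with C15 and C16 left outside the ring as the allene. No stereocentre is formed and the terminal allene has no axial chirality, so C2 and the epoxide are spectators and no remote diastereocontrol is asked for. The step needs bonding at C1 and not at C16 (which would give a 16-membered cycloalkyne) and ring closure and not oligomerisation; the first should follow from the preference of primary 2-alkynyl carbonates to couple through the allenylpalladium form, the second from slow addition at high dilution. The neutral, base-free medium should leave the epoxide, the silyl ether and the E-alkenes untouched.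

Step 13
Reactants: 16 (2S,7S,8S)-ring A allene, C2 silyl ether
Product: 17 (2S,7S,8S)-α-allenol (C2–OH next to the exocyclic allene)
Conditions: Bu4NF, THF, 0 °C
Reagents that add atoms: none
Why: Fluoride-mediated desilylation should free the C2 hydroxyl without touching the allene, the epoxide or the alkenes, and without change at C2.

Step 14
Reactants: 17 (2S,7S,8S)-α-allenol; 18 carbon monoxide
Product: 19 bicyclic 2,5-dihydrofuran methyl ester (ring B closed, CO2Me on C15)
Conditions: Pd(OAc)2 (10 mol %), p-benzoquinone (1.5 equiv), NaOAc (0.5 equiv), CO (1 atm), MeOH–THF, 0 °C to rt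
Reagents that add atoms: methanol, CO; carbon monoxide (18), [C-]#[O+]
Why: Oxidative cyclisation–alkoxycarbonylation of a hydroxyallene: divalent palladium activates the allene, the C2 hydroxyl adds to C16 in 5-endo fashion to leave a C15 vinylpalladium species, CO insertion and methanolysis give the ester, and benzoquinone returns zerovalent palladium to the divalent state, with C2 unchanged because its C–O bond is never broken.

Step 15
Reactants: 19 bicyclic dihydrofuran methyl ester
Product: 20 C17 primary allylic alcohol
Conditions: iBu2AlH (2.5 equiv), CH2Cl2, −78 °C; aq. KNaC4H4O6 work-up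
Reagents that add atoms: none
Why: iBu2AlH reduction of the α,β-unsaturated ester at −78 °C should proceed by 1,2-hydride delivery to the allylic alcohol fast enough to spare the trisubstituted epoxide.

Step 16
Reactants: 20 C17 primary allylic alcohol
Product: 21 target CNP0140293.1
Conditions: Ac2O, pyridine, DMAP (cat.), CH2Cl2, 0 °C
Reagents that add atoms: acetic anhydride, CC(=O)OC(C)=O
Why: DMAP-catalysed acetylation of the primary allylic alcohol should complete the target without disturbing the epoxide or the dihydrofuran.

**Compound list**

1 | (2E,6E)-farnesol | CC(C)=CCC/C(C)=C/CC/C(C)=C/CO | starting material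
2 | (2E,6E)-farnesyl pivalate | CC(C)=CCC/C(C)=C/CC/C(C)=C/COC(=O)C(C)(C)C | intermediate
3 | (2E,6E,10E)-12-hydroxyfarnesyl pivalate | OC/C(C)=C/CC/C(C)=C/CC/C(C)=C/COC(=O)C(C)(C)C | intermediate
4 | (2E,6E,10E)-12-acetoxyfarnesyl pivalate | CC(=O)OC/C(C)=C/CC/C(C)=C/CC/C(C)=C/COC(=O)C(C)(C)C | intermediate
5 | (7S,8S)-7,8-epoxy diester (C13 acetate, C2 pivalate) | CC(=O)OC/C(C)=C/CC[C@]1(C)O[C@H]1CC/C(C)=C/COC(=O)C(C)(C)C | intermediate
6 | (7S,8S)-epoxy C13 allylic alcohol, C2 pivalate | OC/C(C)=C/CC[C@]1(C)O[C@H]1CC/C(C)=C/COC(=O)C(C)(C)C | intermediate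
7 | (7S,8S)-epoxy C13 enal, C2 pivalate | O=C/C(C)=C/CC[C@]1(C)O[C@H]1CC/C(C)=C/COC(=O)C(C)(C)C | intermediate
8 | methyltriphenylphosphonium bromide | C[P+](c1ccccc1)(c1ccccc1)c1ccccc1.[Br-] | starting material
9 | (7S,8S)-epoxy terminal diene, C2 pivalate | C=C/C(C)=C/CC[C@]1(C)O[C@H]1CC/C(C)=C/COC(=O)C(C)(C)C | intermediate
10 | (7S,8S)-epoxy dienyl C2 allylic alcohol | C=C/C(C)=C/CC[C@]1(C)O[C@H]1CC/C(C)=C/CO | intermediate
11 | (7S,8S)-epoxy dienyl C2 enal, fragment 1 | C=C/C(C)=C/CC[C@]1(C)O[C@H]1CC/C(C)=C/C=O | intermediate
12 | methyl prop-2-ynyl carbonate, fragment 2 | C#CCOC(=O)OC | starting material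
13 | (2S,7S,8S)-propargylic alcohol with diene and propargylic carbonate | C=C/C(C)=C/CC[C@]1(C)O[C@H]1CC/C(C)=C/[C@H](O)C#CCOC(=O)OC | intermediate
14 | (2S,7S,8S)-C2 tert-butyldimethylsilyl ether of 13 | C=C/C(C)=C/CC[C@]1(C)O[C@H]1CC/C(C)=C/[C@H](O[Si](C)(C)C(C)(C)C)C#CCOC(=O)OC | intermediate
15 | C14 B-alkyl-9-BBN borane of 14 | B1(C2CCCC1CCC2)CC/C(C)=C/CC[C@]3(C)O[C@H]3CC/C(C)=C/[C@H](O[Si](C)(C)C(C)(C)C)C#CCOC(=O)OC | intermediate
16 | (2S,7S,8S)-14-membered ring A with exocyclic allene at C1, C2 silyl ether | C=C=C1CC/C(C)=C/CC[C@]2(C)O[C@H]2CC/C(C)=C/[C@@H]1O[Si](C)(C)C(C)(C)C | intermediate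
17 | (2S,7S,8S)-α-allenol of ring A | C=C=C1CC/C(C)=C/CC[C@]2(C)O[C@H]2CC/C(C)=C/[C@@H]1O | intermediate
18 | carbon monoxide | [C-]#[O+] | starting material
19 | bicyclic 2,5-dihydrofuran methyl ester | COC(=O)C1=C2CC/C(C)=C/CC[C@]3(C)O[C@H]3CC/C(C)=C/[C@@H]2OC1 | intermediate
20 | C17 primary allylic alcohol | OCC1=C2CC/C(C)=C/CC[C@]3(C)O[C@H]3CC/C(C)=C/[C@@H]2OC1 | intermediate
21 | CNP0140293.1 | CC(=O)OCC1=C2CC/C(C)=C/CC[C@]3(C)O[C@H]3CC/C(C)=C/[C@@H]2OC1 | target

**Step count and risks**

Total step count: 16. Longest linear sequence: 16 steps, from farnesol 1 to target 21; compounds 8, 12 and 18 are bought.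

Steps most likely to fail:

1. Step 12 (the new macrocyclisation). Intermolecular coupling may outrun ring closure and give oligomers. The alkyl group may bond at C16 and give the 16-membered cycloalkyne. The alkylpalladium intermediate may lose a β-hydride before reductive elimination. Fallback with known chemistry, closing ring A at C1–C2 instead of C1–C14; it sets out from 9 and comes back at 17.
   - Hydroboration of 9 with 9-BBN and oxidation with NaBO3 would give the C14 primary alcohol F1.
   - I2, PPh3 and imidazole would give the C14 iodide F2.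
   - The lithium acetylide of tert-butyldimethyl(prop-2-ynyloxy)silane in THF–DMPU would displace iodide and give the silyl-protected 2-alkynol F3.
   - Bu4NF would give the propargylic alcohol F4, and CBr4 with PPh3 (Appel reaction) the propargylic bromide F5.
   - iBu2AlH at −78 °C would remove the pivalate to give the bromo allylic alcohol F6, and MnO2 would give the bromo enal F7.
   - Slow addition of F7 to CrCl2 in THF at high dilution would close ring A. This is an intramolecular Barbier reaction of the Nozaki–Hiyama type, in which 2-alkynyl bromides substituted on the alkyne add to aldehydes through the allenyl terminus. It would give allenol 17 together with its C2 epimer F8, a diastereomer (because of the epoxide) that is removed by chromatography.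
   - In this fallback C2 is not set by a catalyst.

2. Step 14. The vinylpalladium intermediate may be protonated before it captures CO, and the Lewis-acidic divalent palladium in methanol may open the epoxide. The fallback sets out from 17 and comes back at 19. 5-endo iodocyclisation of the α-allenol with N-iodosuccinimide in CH2Cl2 at 0 °C (NaHCO3 buffer) would give the C15 iodo dihydrofuran F9. Methoxycarbonylation of this vinyl iodide under zerovalent palladium catalysis (PdCl2(PPh3)2, CO 1 atm, MeOH, Et3N, DMF, 50 °C) would then give ester 19.

3. Step 10. Facial selectivity in the alkynyl transfer to the β,β-disubstituted enal may be poor. The fallback moves the stereo-determining event to a ketone reduction; it sets out from 11 (with 12) and comes back at 13. Ligand-free Me2Zn-mediated addition of 12 to 11 in toluene would give 13 mixed with its (2R)-epimer F10. Dess–Martin periodinane (NaHCO3 buffer) would oxidise the mixture to the dienynone F11. Reduction with (S)-2-methyl-CBS-oxazaborolidine and catecholborane at −78 °C, the alkynyl arm acting as the small group, would return (2S)-alcohol 13; the catalyst antipode is to be confirmed by Mosher ester analysis.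

**Further compounds**

F1 | step 12 | C14 primary alcohol, (7S,8S)-epoxide, C2 pivalate | OCC/C(C)=C/CC[C@]1(C)O[C@H]1CC/C(C)=C/COC(=O)C(C)(C)C
F2 | step 12 | C14 iodide, (7S,8S)-epoxide, C2 pivalate | ICC/C(C)=C/CC[C@]1(C)O[C@H]1CC/C(C)=C/COC(=O)C(C)(C)C
F3 | step 12 | silyl-protected 2-alkynol (C16 OTBS, C1≡C15 alkyne), C2 pivalate | CC(C)(C)[Si](C)(C)OCC#CCC/C(C)=C/CC[C@]1(C)O[C@H]1CC/C(C)=C/COC(=O)C(C)(C)C
F4 | step 12 | propargylic alcohol (C16 OH), C2 pivalate | OCC#CCC/C(C)=C/CC[C@]1(C)O[C@H]1CC/C(C)=C/COC(=O)C(C)(C)C
F5 | step 12 | propargylic bromide (C16 Br), C2 pivalate | BrCC#CCC/C(C)=C/CC[C@]1(C)O[C@H]1CC/C(C)=C/COC(=O)C(C)(C)C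
F6 | step 12 | bromo allylic alcohol (C16 Br, C2 OH) | BrCC#CCC/C(C)=C/CC[C@]1(C)O[C@H]1CC/C(C)=C/CO
F7 | step 12 | bromo enal (C16 Br, C2 aldehyde) | BrCC#CCC/C(C)=C/CC[C@]1(C)O[C@H]1CC/C(C)=C/C=O
F8 | step 12 | (2R,7S,8S)-α-allenol, C2 epimer of 17 | C=C=C1CC/C(C)=C/CC[C@]2(C)O[C@H]2CC/C(C)=C/[C@H]1O
F9 | step 14 | C15 iodo 2,5-dihydrofuran (ring B closed, iodine on C15) | IC1=C2CC/C(C)=C/CC[C@]3(C)O[C@H]3CC/C(C)=C/[C@@H]2OC1
F10 | step 10 | (2R,7S,8S)-propargylic alcohol, C2 epimer of 13 | C=C/C(C)=C/CC[C@]1(C)O[C@H]1CC/C(C)=C/[C@@H](O)C#CCOC(=O)OC
F11 | step 10 | C2 dienynone with propargylic carbonate | C=C/C(C)=C/CC[C@]1(C)O[C@H]1CC/C(C)=C/C(=O)C#CCOC(=O)OC
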